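The ligand charge is the one setting to choose between Monday's flask and Friday's, so the question is whether it changes which species leads after the run.

    coupling partner + catalyst intermediate B → free catalyst + right-handed product (k1 = 1.0 L mol⁻¹ h⁻¹)
    coupling partner → decomposition product (k2 = 3.9 × 10⁻⁵ h⁻¹)
    free catalyst + added ligand ⇌ idle complex, settled at all times (K3 = 63 L mol⁻¹)
    free catalyst + left-handed substrate ⇌ catalyst intermediate A (K4 = 55 L mol⁻¹, k4 = 6100 L mol⁻¹ h⁻¹)
    coupling partner + catalyst intermediate A → free catalyst + left-handed product (k5 = 26 L mol⁻¹ h⁻¹)
    free catalyst + right-handed substrate ⇌ catalyst intermediate B (K6 = 5.9 L mol⁻¹, k6 = 1900 L mol⁻¹ h⁻¹)

- Monday's: left-handed substrate 0.24 M; coupling partner 0.264 M; free catalyst 3.8 mM; added ligand 12 mM; right-handed substrate 0.24 M; time 12 h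
- Friday's: left-handed substrate 0.24 M; coupling partner 0.264 M; free catalyst 3.8 mM; added ligand 30 mM; right-handed substrate 0.24 M; time 12 h

1. which of these there is most of at the end, counted by the substrate in it, Monday's (left-handed product / right-handed substrate / catalyst intermediate A / left-handed substrate)
2. which of these there is most of at the end, counted by the substrate in it, Friday's (left-handed product / right-handed substrate / catalyst intermediate A / left-handed substrate)
3. how much there is at the end of the one of these that leads, in percent of the left-handed substrate and right-handed substrate together charged: Monday's
4. how much there is at the end of the one of these that leads, in percent of the left-handed substrate and right-handed substrate together charged: Friday's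

- free catalyst is single-handed; left-handed substrate and right-handed substrate are mirror images of each other, charged as a racemate, each of them at the stated concentration
- run time (Monday's): 12 h

Intermediate A returns to free catalyst and left-handed substrate at 111 h⁻¹, faster than it goes on at 6.86 h⁻¹. Intermediate B likewise returns at 322 h⁻¹ and goes on at 0.264 h⁻¹. So each intermediate can be frozen at balance with free catalyst. The two products then form at rates whose ratio, per unit of each substrate, is the selectivity factor s, the binding constant times the coupling constant of the left-handed route over the same product for the right-handed route: s = 242. Free catalyst and coupling partner stand in both rates and cancel, and the added ligand acts through free catalyst, so Monday's and Friday's share this s. The left-handed substrate therefore leaves far more readily, and the ligand changes the pace of both routes together.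

A limit on the right-handed loss follows by freezing coupling partner at its charge and counting no catalyst as held by left-handed substrate. The catalyst then divides by D, one plus the ligand and right-handed binding terms: 3.17 on Monday's, 4.31 on Friday's. The right-handed substrate then decays pseudo-first-order, losing a fraction x of at most 2.24% on Monday's and 1.65% on Friday's. With the catalyst it can hold, it stays above 48.5% on Monday's and 48.9% on Friday's.

To overtake that, left-handed product needs the left-handed substrate down to 2.95% of its charge on Monday's, and 2.17% on Friday's. Integrating the saturating rate with the same frozen values puts this at 16.7 h on Monday's and 20.5 h on Friday's, later than the 12 h of the run. The leader is thus right-handed substrate on Monday's and right-handed substrate on Friday's.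

The forecast names right-handed substrate and right-handed substrate, at 49.7% and 49.7%, holding that “the ligand is a weak competitor next to the substrate”. The figures reckoned here are lower limits, and they stand below the forecast's values in both flasks.

The flask gives right-handed substrate at 49.6% on Monday's and right-handed substrate at 49.7% on Friday's. Left-handed product stands at 31.0% on Monday's and 29.4% on Friday's. On Friday's, 40% of the left-handed charge remains unbound against 99.4% of the right-handed. With s, the right-handed fraction turned to product is close to the logarithm of the inverse left-handed remainder, divided by s. Friday's then gives 0.187% of both substrates charged as right-handed product, and the flask holds 0.193%. Monday's flask read at 3.0 h gives 0.0559% of right-handed product, and it holds 0.0563%.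

The numbers stand for no real mixture; the result is computed.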